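**Strategy.** Ring B is a methylphloroglucinol in which the pyranone must close through O1 (next to C8) while O5 (next to the C6 methyl) stays free; from methylphloroglucinol both phenols flanking C4a compete. The route therefore builds ring B one oxygen short: 4-methylresorcinol offers a single phenol ortho to the acylation site, so 7-hydroxy-2,2,6-trimethylchroman-4-one forms as one regioisomer. The key step then inserts O5 into the peri C5–H bond by C4-carbonyl-directed C–H hydroxylation, giving the unprotected 5,7-dihydroxy-6-methylchromanone whose only free carbon is C8. A standard Mannich/o-quinone methide union with the (R)-acyl ring A completes the target.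

Key step: step 2

Remark on the chemistry: (R)-2-methylbutanoic acid (8) is taken as a commercial single enantiomer and carries the only stereocentre; 3,5-dimethoxy-4-methylphenol (used only in a fallback) is taken as commercial; ring B is numbered as a chroman-4-one (O1, C2–C4, C4a, C5–C8, C8a) and ring A from its acyl-bearing carbon (C1).

**Route**

Step 1
Reactants: 1 4-methylbenzene-1,3-diol (4-methylresorcinol); 2 3-methylbut-2-enoic acid (3,3-dimethylacrylic acid)
Product: 4 7-hydroxy-2,2,6-trimethylchroman-4-one, via open-chain aryl enone 3 (not isolated)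
Conditions: P2O5–MeSO3H, 70 °C
Reagents that add atoms: none
Why: Friedel–Crafts acylation of the resorcinol at C6 (ortho to one OH, para to the other) gives enone 3, whose only ortho phenol closes the pyranone by 6-endo oxa-Michael addition; this standard one-pot chromanone annulation can give only the 7-hydroxy-6-methyl pattern here and forms no stereocentre.

Step 2
Reactants: 4 7-hydroxy-2,2,6-trimethylchroman-4-one
Product: 7 5,7-dihydroxy-2,2,6-trimethylchroman-4-one, via 7-O-trifluoroacetate 5 (not isolated), via bis-trifluoroacetate 6 (not isolated)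
Conditions: [RuCl2(p-cymene)]2 (5 mol %), PhI(OCOCF3)2, CF3CO2H/(CF3CO)2O, 80 °C; then H2O/THF, rt
Reagents that add atoms: [bis(trifluoroacetoxy)iodo]benzene, O=C(OI(OC(=O)C(F)(F)F)c1ccccc1)C(F)(F)F
Why: In CF3CO2H/(CF3CO)2O the 7-OH is first masked as trifluoroacetate 5, which protects the only oxidisable phenol; the Ru(II) carboxylate then binds the C4 carbonyl oxygen and cleaves the peri C5–H bond by carboxylate-assisted metalation to a five-membered ruthenacycle, oxidation by the iodine(III) reagent and C–O reductive elimination give aryl trifluoroacetate 6, and water frees both phenols. The closest known reaction type is the Ru(II)- or Pd(II)-catalysed, ketone-directed ortho C–H oxygenation of aryl ketones, established on tetralones, chromanones and at C5 of chromones and flavones. The step closes no ring and creates no stereocentre. It needs site selectivity for C5–H over C8–H and over the C3 and benzylic C–H bonds, which should hold because C5–H is the only C–H the chelated metal can reach (C8–H lies between two oxygens with no directing group), and a second oxygenation cannot follow because no other ortho C–H exists. It also needs the regiochemistry of the pyranone to stay fixed, which should hold because the ring was closed through O1 in step 1 and O5 appears as an ester that cannot re-close it. The main uncertainty is the rate of metalation next to the C6 methyl group.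

Step 3
Reactants: 8 (R)-2-methylbutanoic acid; 9 2-methylbenzene-1,3,5-triol (2,4,6-trihydroxytoluene)
Product: 11 (R)-2-methyl-1-(2,4,6-trihydroxy-3-methylphenyl)butan-1-one, via (R)-2-methylbutanoyl chloride 10 (not isolated)
Conditions: (COCl)2, DMF (cat.), CH2Cl2, 0 °C → rt; then 9, AlCl3, PhNO2, 0 °C → rt
Reagents that add atoms: none
Why: Oxalyl chloride converts 8 into acid chloride 10 without base, and AlCl3-promoted Friedel–Crafts C-acylation of 9 occurs at one of its two equivalent free carbons; the stereocentre is that of 8, and low temperature is used to limit acylium–ketene equilibration.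

Step 4
Reactants: 11 (R)-2-methyl-1-(2,4,6-trihydroxy-3-methylphenyl)butan-1-one
Product: 12 (R)-1-(2,6-dihydroxy-4-methoxy-3-methylphenyl)-2-methylbutan-1-one
Conditions: MeI (1.0 equiv), K2CO3 (1.0 equiv), acetone, rt
Reagents that add atoms: iodomethane, CI
Why: Williamson O-methylation with one equivalent of weak base should occur at the 4-OH, which is para to the ketone and therefore the most acidic phenol and never chelated to the carbonyl; these mild conditions should not enolise the hindered α-branched ketone.

Step 5
Reactants: 12 (R)-1-(2,6-dihydroxy-4-methoxy-3-methylphenyl)-2-methylbutan-1-one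
Product: 13 (R)-1-{3-[(dimethylamino)methyl]-2,6-dihydroxy-4-methoxy-5-methylphenyl}-2-methylbutan-1-one
Conditions: CH2(NMe2)2, AcOH (cat.), EtOH, rt
Reagents that add atoms: bis(dimethylamino)methane, CN(C)CN(C)C
Why: Mannich aminomethylation by the iminium ion released from the aminal occurs at C5, the only unsubstituted carbon of the phloroglucinol ring.

Step 6
Reactants: 13 (R)-1-{3-[(dimethylamino)methyl]-2,6-dihydroxy-4-methoxy-5-methylphenyl}-2-methylbutan-1-one; 7 5,7-dihydroxy-2,2,6-trimethylchroman-4-one
Product: 15 8-{[2,4-dihydroxy-6-methoxy-5-methyl-3-((2R)-2-methylbutanoyl)phenyl]methyl}-5,7-dihydroxy-2,2,6-trimethylchroman-4-one (target), via o-quinone methide 14 (not isolated)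
Conditions: AcOH (1 equiv), dioxane, 80 °C
Reagents that add atoms: none
Why: Thermal loss of dimethylamine from the phenolic Mannich base gives o-quinone methide 14, which is captured in a Friedel–Crafts-type conjugate addition by C8 of 7, the only free aromatic carbon in either partner, so only the crossed diarylmethane can form; the acetic acid buffer and 80 °C are chosen to avoid base-induced opening of the chromanone and to leave the stereocentre untouched.

**Compound list**

1 | 4-methylbenzene-1,3-diol (4-methylresorcinol) | Cc1ccc(O)cc1O | starting material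
2 | 3-methylbut-2-enoic acid | CC(C)=CC(=O)O | starting material
3 | 1-(2,4-dihydroxy-5-methylphenyl)-3-methylbut-2-en-1-one | CC(C)=CC(=O)c1cc(C)c(O)cc1O | intermediate
4 | 7-hydroxy-2,2,6-trimethylchroman-4-one | Cc1cc2c(cc1O)OC(C)(C)CC2=O | intermediate
5 | 2,2,6-trimethyl-4-oxochroman-7-yl trifluoroacetate | Cc1cc2c(cc1OC(=O)C(F)(F)F)OC(C)(C)CC2=O | intermediate
6 | 2,2,6-trimethyl-4-oxochromane-5,7-diyl bis(trifluoroacetate) | Cc1c(OC(=O)C(F)(F)F)cc2c(c1OC(=O)C(F)(F)F)C(=O)CC(C)(C)O2 | intermediate
7 | 5,7-dihydroxy-2,2,6-trimethylchroman-4-one | Cc1c(O)cc2c(c1O)C(=O)CC(C)(C)O2 | intermediate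
8 | (R)-2-methylbutanoic acid | CC[C@@H](C)C(=O)O | starting material
9 | 2-methylbenzene-1,3,5-triol (2,4,6-trihydroxytoluene) | Cc1c(O)cc(O)cc1O | starting material
10 | (R)-2-methylbutanoyl chloride | CC[C@@H](C)C(=O)Cl | intermediate
11 | (R)-2-methyl-1-(2,4,6-trihydroxy-3-methylphenyl)butan-1-one | CC[C@@H](C)C(=O)c1c(O)cc(O)c(C)c1O | intermediate
12 | (R)-1-(2,6-dihydroxy-4-methoxy-3-methylphenyl)-2-methylbutan-1-one | CC[C@@H](C)C(=O)c1c(O)c(C)c(OC)cc1O | intermediate
13 | (R)-1-{3-[(dimethylamino)methyl]-2,6-dihydroxy-4-methoxy-5-methylphenyl}-2-methylbutan-1-one | CC[C@@H](C)C(=O)c1c(O)c(C)c(OC)c(CN(C)C)c1O | intermediate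
14 | (R)-3-hydroxy-5-methoxy-4-methyl-2-(2-methylbutanoyl)-6-methylidenecyclohexa-2,4-dien-1-one | CC[C@@H](C)C(=O)C1=C(O)C(C)=C(OC)C(=C)C1=O | intermediate
15 | 8-{[2,4-dihydroxy-6-methoxy-5-methyl-3-((2R)-2-methylbutanoyl)phenyl]methyl}-5,7-dihydroxy-2,2,6-trimethylchroman-4-one | CC[C@@H](C)C(=O)c1c(O)c(C)c(OC)c(Cc2c(O)c(C)c(O)c3c2OC(C)(C)CC3=O)c1O | target

**Count**

Total steps: 6. Longest linear sequence: 4 steps (steps 3, 4, 5, 6).

**Steps most likely to fail**

Step 2 (key step). Cyclometalation at C5–H may be slow because the C6 methyl flanks the bond, so that undirected oxidation of the alkoxyarene or α-oxygenation of the ketone by the iodine(III) reagent takes over. The fallback buys the oxygen pattern and fixes the regiochemistry by protection instead of C–H oxidation. It sets out from 2. Condensation of 2 with 3,5-dimethoxy-4-methylphenol F1 in P2O5–MeSO3H at 70 °C passes through 1-(2-hydroxy-4,6-dimethoxy-5-methylphenyl)-3-methylbut-2-en-1-one F2, which can close only through its single free phenol, and should give 5,7-dimethoxy-2,2,6-trimethylchroman-4-one F3. BBr3 (CH2Cl2, −78 °C → rt) then cleaves both methyl ethers. The fallback comes back to the route at 7.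

Step 6. The liberated amine may open the pyranone by retro-oxa-Michael reaction at 80 °C and let it re-close through O5, which would scramble the 6-methyl/8-benzyl pattern. Alternatively, the o-quinone methide from 13 may form sluggishly because both of its phenols are hydrogen-bonded, and may then be captured at oxygen or by 13 itself. The fallback reverses the polarity and generates the o-quinone methide on ring B at room temperature. It sets out from 7 and 12. Compound 7 is aminomethylated at C8 with CH2(NMe2)2 to 8-[(dimethylamino)methyl]-5,7-dihydroxy-2,2,6-trimethylchroman-4-one F4, and MeI quaternises this to [(5,7-dihydroxy-2,2,6-trimethyl-4-oxochroman-8-yl)methyl]trimethylammonium iodide F5. With NaHCO3 in MeCN/H2O at rt, F5 should lose trimethylamine to give 5-hydroxy-2,2,6-trimethyl-8-methylidene-2,3-dihydrochromene-4,7-dione F6, which C5 of 12 captures. The fallback comes back at 15.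

Step 3. The α-stereocentre may partly racemise through acylium–ketene equilibration under AlCl3, and a second acylation may occur at the other free carbon; imperfect mono-O-methylation in step 4 is bypassed by the same detour. The fallback uses a fully O-methylated arene, a mild Lewis acid and chelation-controlled demethylation instead of selective methylation. It sets out from 10. Acylation of 2,4,6-trimethoxytoluene F7 with 10 and SnCl4 in CH2Cl2 at −40 °C should give (R)-2-methyl-1-(2,4,6-trimethoxy-3-methylphenyl)butan-1-one F8. BCl3 (CH2Cl2, 0 °C → rt) should then remove only the two methyl ethers ortho to the carbonyl. The fallback comes back at 12.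

**Further compounds**

F1 | step 2 | 3,5-dimethoxy-4-methylphenol | Cc1c(OC)cc(O)cc1OC
F2 | step 2 | 1-(2-hydroxy-4,6-dimethoxy-5-methylphenyl)-3-methylbut-2-en-1-one | CC(C)=CC(=O)c1c(O)cc(OC)c(C)c1OC
F3 | step 2 | 5,7-dimethoxy-2,2,6-trimethylchroman-4-one | Cc1c(OC)cc2c(c1OC)C(=O)CC(C)(C)O2
F4 | step 6 | 8-[(dimethylamino)methyl]-5,7-dihydroxy-2,2,6-trimethylchroman-4-one | Cc1c(O)c(CN(C)C)c2c(c1O)C(=O)CC(C)(C)O2
F5 | step 6 | [(5,7-dihydroxy-2,2,6-trimethyl-4-oxochroman-8-yl)methyl]trimethylammonium iodide | C[N+](C)(C)Cc1c(O)c(C)c(O)c2c1OC(C)(C)CC2=O.[I-]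
F6 | step 6 | 5-hydroxy-2,2,6-trimethyl-8-methylidene-2,3-dihydrochromene-4,7-dione | C=C1C(=O)C(C)=C(O)C2=C1OC(C)(C)CC2=O
F7 | step 3 | 2,4,6-trimethoxytoluene | Cc1c(OC)cc(OC)cc1OC
F8 | step 3 | (R)-2-methyl-1-(2,4,6-trimethoxy-3-methylphenyl)butan-1-one | CC[C@@H](C)C(=O)c1c(OC)c(C)c(OC)cc1OC
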